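**Plan**

- Retrosynthetic cuts, in order: the C2–C1' aryl bond (conjugate arylation of a chromone); the one-carbon unit C2 of ring C (bonds C3–C2 and O1–C2); the C4a–C4 acetyl bond; the two C–C bonds that turn a carboxyl carbon into the isopropenyl group; last, C1''–C2'' together with an O1–acyl bond.
- Enabling feature: C8 of ring A lies between the two phenol oxygens (O1 on C8a and the oxygen on C7). O1–C8a–C8–C1'' is therefore a latent o-quinone methide, and the isopropenyl carbon on C2'' can be carried as a carboxyl carbon tied to O1 in a six-membered lactone.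
- Forward: a symmetrical bis-silyloxybenzyl bromide (ring A) and an acyl imidazole (C2''–C5'') are annulated to a 3-alkyldihydrocoumarin. The lactone is opened to a Weinreb amide and its carbon becomes the isopropenyl group. The freed oxygen directs acetylation of C4a, pyranone ring C is closed, ring B is added last and the silyl groups are removed.
- Stereochemistry: C2'' (R) comes from the chiral triazolium carbene in the annulation; C2 (S) comes from the chiral Pd–pyridinooxazoline catalyst in the chromone arylation.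

Key step: step 8

Remark 1: the two silyloxy groups of bromide 5 are equivalent, so the oxygen that ends up in the lactone is arbitrary; it is carried on as O1 of the flavanone, and the surviving silyl ether becomes the 7-OH.
Remark 2: catalyst-bound species, and metal alkoxides, chelates or borates that are only hydrolysed at work-up, are not numbered; species consumed by a second reagent in the same flask are.
Remark 3: the absolute sense of both catalytic asymmetric steps is assigned by analogy; the catalyst antipode is to be used if a model run shows the opposite sense.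

**Route**

Step 1
Reactants: 1 2,4,6-trihydroxybenzaldehyde
Product: 2 2,6-dihydroxy-4-methoxybenzaldehyde
Conditions: Me2SO4 (1.0 equiv), K2CO3 (1.0 equiv), acetone, 0 °C → rt
Reagents that add atoms: dimethyl sulfate, COS(=O)(=O)OC
Why: Williamson O-methylation, in which the 4-OH is the most acidic phenol and the only one not hydrogen-bonded to the aldehyde, so one equivalent of base and of a hard methylating agent should methylate it preferentially, over-methylated material being removed by chromatography.

Step 2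
Reactants: 2 2,6-dihydroxy-4-methoxybenzaldehyde
Product: 3 2,6-bis(tert-butyldimethylsilyloxy)-4-methoxybenzaldehyde
Conditions: TBSCl, imidazole, DMF, rt
Reagents that add atoms: tert-butyldimethylsilyl chloride, CC(C)(C)[Si](C)(C)Cl
Why: Standard phenol silylation with silyl chloride/imidazole in DMF, forcing enough to cap both hydrogen-bonded hydroxyl groups.

Step 3
Reactants: 3 2,6-bis(tert-butyldimethylsilyloxy)-4-methoxybenzaldehyde
Product: 4 [2,6-bis(tert-butyldimethylsilyloxy)-4-methoxyphenyl]methanol
Conditions: DIBAL-H, CH2Cl2, −78 °C; Rochelle salt work-up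
Reagents that add atoms: none
Why: Hydride reduction of the aldehyde at low temperature gives an aluminium alkoxide that is too weakly nucleophilic to trigger the aryl-O to benzyl-O silyl migration that free alkoxides can cause.

Step 4
Reactants: 4 [2,6-bis(tert-butyldimethylsilyloxy)-4-methoxyphenyl]methanol
Product: 5 2-(bromomethyl)-1,3-bis(tert-butyldimethylsilyloxy)-5-methoxybenzene
Conditions: CBr4, PPh3, CH2Cl2, 0 °C; pentane, cold filtration; used at once
Reagents that add atoms: carbon tetrabromide, BrC(Br)(Br)Br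
Why: Appel bromination under neutral conditions should convert the benzylic alcohol cleanly, and because this very electron-rich bromide ionises easily it is freed from phosphine oxide without chromatography and taken straight into step 8.

Step 5
Reactants: 6 5-oxohexanoic acid
Product: 7 5-hydroxy-5-methylhexanoic acid
Conditions: MeMgBr (2.5 equiv), THF, −20 → 0 °C; aq. NH4Cl, then citric acid to pH 4, cold
Reagents that add atoms: methylmagnesium bromide, C[Mg]Br
Why: Grignard addition to the ketone, in which the first equivalent turns the acid into an unreactive carboxylate and the second adds to the carbonyl, with a cold and weakly acidic work-up to limit lactonisation of the δ-hydroxy acid.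

Step 6
Reactants: 7 5-hydroxy-5-methylhexanoic acid
Product: 9 5-methyl-5-(triethylsilyloxy)hexanoic acid, via bis-silyl ester 8 (not isolated)
Conditions: TESOTf (2.3 equiv), 2,6-lutidine, CH2Cl2, −78 → 0 °C; then K2CO3 (cat.), MeOH/H2O, 0 °C
Reagents that add atoms: triethylsilyl triflate, CC[Si](CC)(CC)OS(=O)(=O)C(F)(F)F
Why: Silyl triflate/2,6-lutidine silylation is strong enough for a tertiary alcohol, and the silyl ester formed alongside is far more labile than the tertiary silyl ether, so mild aqueous methanolysis should cleave it selectively.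

Step 7
Reactants: 9 5-methyl-5-(triethylsilyloxy)hexanoic acid
Product: 10 1-[5-methyl-5-(triethylsilyloxy)hexanoyl]-1H-imidazole
Conditions: CDI, CH2Cl2, rt
Reagents that add atoms: 1,1'-carbonyldiimidazole, O=C(n1ccnc1)n1ccnc1
Why: Carbonyldiimidazole activation of the acid gives the acyl imidazole with loss of CO2 and imidazole under neutral conditions that leave the tertiary silyl ether untouched.

Step 8
Reactants: 5 2-(bromomethyl)-1,3-bis(tert-butyldimethylsilyloxy)-5-methoxybenzene; 10 1-[5-methyl-5-(triethylsilyloxy)hexanoyl]-1H-imidazole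
Product: 12 (3R)-5-(tert-butyldimethylsilyloxy)-7-methoxy-3-[3-methyl-3-(triethylsilyloxy)butyl]-3,4-dihydro-2H-chromen-2-one, via quinone methide 11 (not isolated)
Conditions: aminoindanol-derived N-mesityl triazolium BF4 (15 mol %; enantiomer chosen to give 3R), CsF (1.3 equiv), 18-crown-6, 4 Å MS, THF, −20 °C → rt; 5 added slowly
Reagents that add atoms: none
Why: The free carbene is acylated by 10 and the acyl azolium is deprotonated by the released imidazolide to a (Z)-azolium enolate, while fluoride removes one aryl silyl group of 5 and the phenoxide expels bromide to give quinone methide 11. Michael addition of the enolate carbon to the exocyclic CH2 of 11 forms C1''–C2'' and restores the aromatic ring; the closest known reaction type is the carbene-catalysed formal [4+2] annulation of acyl-imidazole-derived azolium enolates with fluoride-generated o-quinone methides. The phenoxide then closes the six-membered lactone by 6-exo-trig O-acylation on the acyl azolium, which releases the carbene. C2'' is set by the chiral triazolium, whose fused indane wall should shield one enolate face so that 11 adds to the Si face of C2'', giving 3R. No site selectivity is needed because the two silyloxy groups flanking the CH2Br carbon are equivalent; the tertiary alkyl silyl ether and the second aryl silyl ether should survive because fluoride is limited to a small excess and aryl O–Si cleavage at the benzyl bromide stage is much the fastest process. Slow addition of 5 keeps 11 dilute and should suppress its dimerisation.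

Step 9
Reactants: 12 (3R)-5-(tert-butyldimethylsilyloxy)-7-methoxy-3-[3-methyl-3-(triethylsilyloxy)butyl]-3,4-dihydro-2H-chromen-2-one
Product: 13 (2R)-2-{[2-(tert-butyldimethylsilyloxy)-6-hydroxy-4-methoxyphenyl]methyl}-N-methoxy-N,5-dimethyl-5-(triethylsilyloxy)hexanamide
Conditions: MeNH(OMe)·HCl, AlMe3, CH2Cl2, 0 °C → rt; crude product carried on
Reagents that add atoms: N,O-dimethylhydroxylamine hydrochloride, CNOC.Cl
Why: Weinreb aminolysis of the aryl lactone with the aluminium amide is weakly basic, so C2'' should not epimerise, and the phenol is used crude to forestall relactonisation.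

Step 10
Reactants: 13 (2R)-2-{[2-(tert-butyldimethylsilyloxy)-6-hydroxy-4-methoxyphenyl]methyl}-N-methoxy-N,5-dimethyl-5-(triethylsilyloxy)hexanamide
Product: 14 (2R)-2-{[2-(tert-butyldimethylsilyloxy)-4-methoxy-6-(methoxymethoxy)phenyl]methyl}-N-methoxy-N,5-dimethyl-5-(triethylsilyloxy)hexanamide
Conditions: MOMCl, i-Pr2NEt, CH2Cl2, 0 °C → rt
Reagents that add atoms: chloromethyl methyl ether, COCCl
Why: O-alkylation of the phenol with MOMCl and Hünig's base (no free phenoxide, hence no relactonisation) installs a group that later directs ortho-metalation.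

Step 11
Reactants: 14 (2R)-2-{[2-(tert-butyldimethylsilyloxy)-4-methoxy-6-(methoxymethoxy)phenyl]methyl}-N-methoxy-N,5-dimethyl-5-(triethylsilyloxy)hexanamide
Product: 15 (3R)-3-{[2-(tert-butyldimethylsilyloxy)-4-methoxy-6-(methoxymethoxy)phenyl]methyl}-6-methyl-6-(triethylsilyloxy)heptan-2-one
Conditions: MeMgBr, THF, 0 °C; cold aq. NH4Cl
Reagents that add atoms: methylmagnesium bromide, C[Mg]Br
Why: Weinreb ketone synthesis, in which the chelated tetrahedral adduct prevents over-addition and a cold buffered quench keeps the new α-stereogenic ketone away from base.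

Step 12
Reactants: 15 (3R)-3-{[2-(tert-butyldimethylsilyloxy)-4-methoxy-6-(methoxymethoxy)phenyl]methyl}-6-methyl-6-(triethylsilyloxy)heptan-2-one
Product: 16 1-(tert-butyldimethylsilyloxy)-5-methoxy-3-(methoxymethoxy)-2-[(2R)-5-methyl-2-(prop-1-en-2-yl)-5-(triethylsilyloxy)hexyl]benzene
Conditions: Cp2TiMe2, toluene, 70 °C, dark
Reagents that add atoms: dimethyltitanocene, [CH3-].[CH3-].[Ti+4].c1cc[cH-]c1.c1cc[cH-]c1
Why: Petasis methylenation through thermally generated Cp2Ti=CH2 is non-basic and therefore suited to an enolisable ketone with an α-stereocentre, after which C2'' is allylic and no longer epimerisable.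

Step 13
Reactants: 16 1-(tert-butyldimethylsilyloxy)-5-methoxy-3-(methoxymethoxy)-2-[(2R)-5-methyl-2-(prop-1-en-2-yl)-5-(triethylsilyloxy)hexyl]benzene
Product: 18 1-{4-(tert-butyldimethylsilyloxy)-6-methoxy-2-(methoxymethoxy)-3-[(2R)-5-methyl-2-(prop-1-en-2-yl)-5-(triethylsilyloxy)hexyl]phenyl}ethan-1-one, via aryllithium 17 (not isolated)
Conditions: n-BuLi, TMEDA, THF, −20 → 0 °C; then MeCON(OMe)Me, −78 °C → rt
Reagents that add atoms: N-methoxy-N-methylacetamide, CC(=O)N(C)OC
Why: Directed ortho-metalation followed by Weinreb acylation, in which the ring CH between OMOM and OMe is doubly activated while the bulky silyloxy group does not direct, and the lithiated carbon is para to the silyl ether so no O-to-C silyl migration can occur.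

Step 14
Reactants: 18 1-{4-(tert-butyldimethylsilyloxy)-6-methoxy-2-(methoxymethoxy)-3-[(2R)-5-methyl-2-(prop-1-en-2-yl)-5-(triethylsilyloxy)hexyl]phenyl}ethan-1-one
Product: 19 1-{4-(tert-butyldimethylsilyloxy)-2-hydroxy-6-methoxy-3-[(2R)-5-methyl-2-(prop-1-en-2-yl)-5-(triethylsilyloxy)hexyl]phenyl}ethan-1-one
Conditions: ZnBr2, n-PrSH, CH2Cl2, 0 °C, 10 min
Reagents that add atoms: none
Why: Lewis acid/thiol cleavage of the aryl MOM ether is fast at 0 °C, is helped by chelation to the ortho carbonyl, and should leave the silyl ethers and the isopropenyl group alone.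

Step 15
Reactants: 19 1-{4-(tert-butyldimethylsilyloxy)-2-hydroxy-6-methoxy-3-[(2R)-5-methyl-2-(prop-1-en-2-yl)-5-(triethylsilyloxy)hexyl]phenyl}ethan-1-one
Product: 21 7-(tert-butyldimethylsilyloxy)-5-methoxy-8-[(2R)-5-methyl-2-(prop-1-en-2-yl)-5-(triethylsilyloxy)hexyl]-4H-chromen-4-one, via enaminone 20 (not isolated)
Conditions: Me2NCH(OMe)2, toluene, 70 °C; then PPTS, CH2Cl2, 40 °C
Reagents that add atoms: N,N-dimethylformamide dimethyl acetal, COC(OC)N(C)C
Why: The standard chromone synthesis from an o-hydroxyacetophenone (enaminone formation, then 6-endo-trig oxa-Michael addition of the phenol and loss of dimethylamine), run with a buffered acid so that the tertiary silyl ether and the alkene are spared.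

Step 16
Reactants: 22 4-bromo-3-methoxyphenol
Product: 23 (4-bromo-3-methoxyphenoxy)(tert-butyl)dimethylsilane
Conditions: TBSCl, imidazole, DMF, rt
Reagents that add atoms: tert-butyldimethylsilyl chloride, CC(C)(C)[Si](C)(C)Cl
Why: Routine silylation of an unhindered phenol.

Step 17
Reactants: 23 (4-bromo-3-methoxyphenoxy)(tert-butyl)dimethylsilane
Product: 25 [4-(tert-butyldimethylsilyloxy)-2-methoxyphenyl]boronic acid, via aryllithium 24 (not isolated)
Conditions: n-BuLi, THF, −78 °C; B(Oi-Pr)3, −78 °C → rt; aq. NH4Cl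
Reagents that add atoms: triisopropyl borate, CC(C)OB(OC(C)C)OC(C)C; water, O
Why: Lithium–bromine exchange, borylation and hydrolysis of the borate, with the lithiated carbon para to the silyloxy group so that silyl migration cannot interfere.

Step 18
Reactants: 21 7-(tert-butyldimethylsilyloxy)-5-methoxy-8-[(2R)-5-methyl-2-(prop-1-en-2-yl)-5-(triethylsilyloxy)hexyl]-4H-chromen-4-one; 25 [4-(tert-butyldimethylsilyloxy)-2-methoxyphenyl]boronic acid
Product: 26 (2S)-7-(tert-butyldimethylsilyloxy)-2-[4-(tert-butyldimethylsilyloxy)-2-methoxyphenyl]-5-methoxy-8-[(2R)-5-methyl-2-(prop-1-en-2-yl)-5-(triethylsilyloxy)hexyl]-2,3-dihydro-4H-chromen-4-one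
Conditions: Pd(OCOCF3)2 (10 mol %), (R)-t-BuPyOx (12 mol %), NH4PF6, H2O, ClCH2CH2Cl, 50 °C; 25 in excess
Reagents that add atoms: none
Why: Pd(II)/pyridinooxazoline-catalysed asymmetric conjugate addition of an arylboronic acid to a chromone (transmetalation, face-selective carbopalladation of C2=C3, protonolysis of the Pd enolate) should set C2 under ligand control, the (R)-ligand being expected by analogy with cyclic enones to give 2S, in a near-neutral medium that avoids ring opening of the flavanone.

Step 19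
Reactants: 26 (2S)-7-(tert-butyldimethylsilyloxy)-2-[4-(tert-butyldimethylsilyloxy)-2-methoxyphenyl]-5-methoxy-8-[(2R)-5-methyl-2-(prop-1-en-2-yl)-5-(triethylsilyloxy)hexyl]-2,3-dihydro-4H-chromen-4-one
Product: 27 (2S)-7-hydroxy-2-(4-hydroxy-2-methoxyphenyl)-8-[(2R)-5-hydroxy-5-methyl-2-(prop-1-en-2-yl)hexyl]-5-methoxy-2,3-dihydro-4H-chromen-4-one (HY-N7794)
Conditions: HF·pyridine, pyridine, THF, 0 °C → rt
Reagents that add atoms: none
Why: Buffered fluoride desilylation should remove both aryl silyl ethers and the tertiary triethylsilyl ether without forming a phenoxide that could open ring C by retro-oxa-Michael reaction and scramble C2, and without acid strong enough to add the tertiary alcohol to the isopropenyl group.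

**Compound list**

1 | 2,4,6-trihydroxybenzaldehyde | O=Cc1c(O)cc(O)cc1O | starting material
2 | 2,6-dihydroxy-4-methoxybenzaldehyde | COc1cc(O)c(C=O)c(O)c1 | intermediate
3 | 2,6-bis(tert-butyldimethylsilyloxy)-4-methoxybenzaldehyde | COc1cc(O[Si](C)(C)C(C)(C)C)c(C=O)c(O[Si](C)(C)C(C)(C)C)c1 | intermediate
4 | [2,6-bis(tert-butyldimethylsilyloxy)-4-methoxyphenyl]methanol | COc1cc(O[Si](C)(C)C(C)(C)C)c(CO)c(O[Si](C)(C)C(C)(C)C)c1 | intermediate
5 | 2-(bromomethyl)-1,3-bis(tert-butyldimethylsilyloxy)-5-methoxybenzene | COc1cc(O[Si](C)(C)C(C)(C)C)c(CBr)c(O[Si](C)(C)C(C)(C)C)c1 | intermediate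
6 | 5-oxohexanoic acid | CC(=O)CCCC(=O)O | starting material
7 | 5-hydroxy-5-methylhexanoic acid | CC(C)(O)CCCC(=O)O | intermediate
8 | triethylsilyl 5-methyl-5-(triethylsilyloxy)hexanoate (bis-silyl ester) | CC[Si](CC)(CC)OC(=O)CCCC(C)(C)O[Si](CC)(CC)CC | intermediate (not isolated)
9 | 5-methyl-5-(triethylsilyloxy)hexanoic acid | CC[Si](CC)(CC)OC(C)(C)CCCC(=O)O | intermediate
10 | 1-[5-methyl-5-(triethylsilyloxy)hexanoyl]-1H-imidazole | O=C(CCCC(C)(C)O[Si](CC)(CC)CC)n1ccnc1 | intermediate
11 | 5-(tert-butyldimethylsilyloxy)-3-methoxy-6-methylidenecyclohexa-2,4-dien-1-one (quinone methide) | C=C1C(=O)C=C(OC)C=C1O[Si](C)(C)C(C)(C)C | intermediate (not isolated)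
12 | (3R)-5-(tert-butyldimethylsilyloxy)-7-methoxy-3-[3-methyl-3-(triethylsilyloxy)butyl]-3,4-dihydro-2H-chromen-2-one | O=C1Oc2cc(OC)cc(O[Si](C)(C)C(C)(C)C)c2C[C@H]1CCC(C)(C)O[Si](CC)(CC)CC | intermediate
13 | (2R)-2-{[2-(tert-butyldimethylsilyloxy)-6-hydroxy-4-methoxyphenyl]methyl}-N-methoxy-N,5-dimethyl-5-(triethylsilyloxy)hexanamide | CON(C)C(=O)[C@H](CCC(C)(C)O[Si](CC)(CC)CC)Cc1c(O)cc(OC)cc1O[Si](C)(C)C(C)(C)C | intermediate
14 | (2R)-2-{[2-(tert-butyldimethylsilyloxy)-4-methoxy-6-(methoxymethoxy)phenyl]methyl}-N-methoxy-N,5-dimethyl-5-(triethylsilyloxy)hexanamide | CON(C)C(=O)[C@H](CCC(C)(C)O[Si](CC)(CC)CC)Cc1c(OCOC)cc(OC)cc1O[Si](C)(C)C(C)(C)C | intermediate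
15 | (3R)-3-{[2-(tert-butyldimethylsilyloxy)-4-methoxy-6-(methoxymethoxy)phenyl]methyl}-6-methyl-6-(triethylsilyloxy)heptan-2-one | CC(=O)[C@H](CCC(C)(C)O[Si](CC)(CC)CC)Cc1c(OCOC)cc(OC)cc1O[Si](C)(C)C(C)(C)C | intermediate
16 | 1-(tert-butyldimethylsilyloxy)-5-methoxy-3-(methoxymethoxy)-2-[(2R)-5-methyl-2-(prop-1-en-2-yl)-5-(triethylsilyloxy)hexyl]benzene | C=C(C)[C@H](CCC(C)(C)O[Si](CC)(CC)CC)Cc1c(OCOC)cc(OC)cc1O[Si](C)(C)C(C)(C)C | intermediate
17 | aryllithium of 16, lithiated between OMOM and OMe | C=C(C)[C@H](CCC(C)(C)O[Si](CC)(CC)CC)Cc1c(OCOC)c([Li])c(OC)cc1O[Si](C)(C)C(C)(C)C | intermediate (not isolated)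
18 | 1-{4-(tert-butyldimethylsilyloxy)-6-methoxy-2-(methoxymethoxy)-3-[(2R)-5-methyl-2-(prop-1-en-2-yl)-5-(triethylsilyloxy)hexyl]phenyl}ethan-1-one | C=C(C)[C@H](CCC(C)(C)O[Si](CC)(CC)CC)Cc1c(OCOC)c(C(C)=O)c(OC)cc1O[Si](C)(C)C(C)(C)C | intermediate
19 | 1-{4-(tert-butyldimethylsilyloxy)-2-hydroxy-6-methoxy-3-[(2R)-5-methyl-2-(prop-1-en-2-yl)-5-(triethylsilyloxy)hexyl]phenyl}ethan-1-one | C=C(C)[C@H](CCC(C)(C)O[Si](CC)(CC)CC)Cc1c(O)c(C(C)=O)c(OC)cc1O[Si](C)(C)C(C)(C)C | intermediate
20 | (2E)-1-{4-(tert-butyldimethylsilyloxy)-2-hydroxy-6-methoxy-3-[(2R)-5-methyl-2-(prop-1-en-2-yl)-5-(triethylsilyloxy)hexyl]phenyl}-3-(dimethylamino)prop-2-en-1-one (enaminone) | C=C(C)[C@H](CCC(C)(C)O[Si](CC)(CC)CC)Cc1c(O)c(C(=O)/C=C/N(C)C)c(OC)cc1O[Si](C)(C)C(C)(C)C | intermediate (not isolated)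
21 | 7-(tert-butyldimethylsilyloxy)-5-methoxy-8-[(2R)-5-methyl-2-(prop-1-en-2-yl)-5-(triethylsilyloxy)hexyl]-4H-chromen-4-one | C=C(C)[C@H](CCC(C)(C)O[Si](CC)(CC)CC)Cc1c(O[Si](C)(C)C(C)(C)C)cc(OC)c2c1occc2=O | intermediate
22 | 4-bromo-3-methoxyphenol | COc1cc(O)ccc1Br | starting material
23 | (4-bromo-3-methoxyphenoxy)(tert-butyl)dimethylsilane | COc1cc(O[Si](C)(C)C(C)(C)C)ccc1Br | intermediate
24 | [4-(tert-butyldimethylsilyloxy)-2-methoxyphenyl]lithium | COc1cc(O[Si](C)(C)C(C)(C)C)ccc1[Li] | intermediate (not isolated)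
25 | [4-(tert-butyldimethylsilyloxy)-2-methoxyphenyl]boronic acid | COc1cc(O[Si](C)(C)C(C)(C)C)ccc1B(O)O | intermediate
26 | (2S)-7-(tert-butyldimethylsilyloxy)-2-[4-(tert-butyldimethylsilyloxy)-2-methoxyphenyl]-5-methoxy-8-[(2R)-5-methyl-2-(prop-1-en-2-yl)-5-(triethylsilyloxy)hexyl]-2,3-dihydro-4H-chromen-4-one | C=C(C)[C@H](CCC(C)(C)O[Si](CC)(CC)CC)Cc1c(O[Si](C)(C)C(C)(C)C)cc(OC)c2c1O[C@H](c1ccc(O[Si](C)(C)C(C)(C)C)cc1OC)CC2=O | intermediate
27 | (2S)-7-hydroxy-2-(4-hydroxy-2-methoxyphenyl)-8-[(2R)-5-hydroxy-5-methyl-2-(prop-1-en-2-yl)hexyl]-5-methoxy-2,3-dihydro-4H-chromen-4-one (HY-N7794) | C=C(C)[C@H](CCC(C)(C)O)Cc1c(O)cc(OC)c2c1O[C@H](c1ccc(O)cc1OC)CC2=O | target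

**Step count and risks**

Total: 19 steps. Longest linear sequence: 14 steps (steps 1–4, 8–15, 18, 19).

The three steps most likely to fail:

Step 8. The azolium enolate of an unbranched alkyl acyl donor may be consumed by self-condensation faster than it adds to the quinone methide. It may also add with insufficient facial selectivity, and the fluoride may strip the second aryl silyl group or the labile bromide may ionise before use. The fallback makes the same C1''–C2'' bond by auxiliary-controlled enolate alkylation. It sets out from acid 9 and bromide 5. Acid 9 is converted with pivaloyl chloride and Et3N into the mixed pivalic anhydride F1, which acylates (S)-4-benzyloxazolidin-2-one (LiCl, Et3N, THF) to give the N-acyl oxazolidinone F2. Its sodium (Z)-enolate (NaHMDS, THF, −78 °C) should be alkylated by 5 on the face opposite the benzyl group to give the (2R)-alkylated imide F3. One equivalent of TBAF at 0 °C then frees one of the two equivalent phenols, which should lactonise onto the exocyclic imide carbonyl with loss of the auxiliary. The route is rejoined at lactone 12.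

Step 18. Carbopalladation of the electron-rich 5-methoxychromone may be slow, so that protodeboronation of the ortho-methoxy boronic acid wins. The isopropenyl group may also intercept the aryl–palladium species, or facial discrimination may be poor. The fallback builds ring C from the acetophenone and sets out from 19. Compound 19 is condensed with 4-(tert-butyldimethylsilyloxy)-2-methoxybenzaldehyde F7 (from commercial 4-hydroxy-2-methoxybenzaldehyde, TBSCl, imidazole) under pyrrolidine/AcOH catalysis in toluene at 60 °C. This should give the 2'-hydroxychalcone F8, which equilibrates by oxa-Michael closure to the flavanone as both C2 epimers, 26 and its (2R) epimer F9. Because C2'' is fixed these are diastereomers and should be separable by preparative HPLC, and F9 can be returned to the same amine-mediated equilibrium. The route is rejoined at 26.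

Step 13. Metalation may stray to the benzylic or allylic positions, or the hindered aryllithium may only deprotonate the acetamide and return 16. The fallback brings in the acetyl group by phenoxide-directed electrophilic substitution and sets out from 16. The MOM group is removed (ZnBr2, n-PrSH) to give 3-(tert-butyldimethylsilyloxy)-5-methoxy-2-[(2R)-5-methyl-2-(prop-1-en-2-yl)-5-(triethylsilyloxy)hexyl]phenol F4. Magnesium-mediated ortho-formylation (MgCl2, Et3N, paraformaldehyde, THF, reflux) should place CHO at the only free position ortho to the OH, giving the salicylaldehyde F5. Excess MeMgBr should give the 1-arylethanol F6 as a mixture at the carbinol centre, which is of no consequence. MnO2 oxidation returns to the route at 19.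

**Further compounds**

F1 | step 8 | 5-methyl-5-(triethylsilyloxy)hexanoic pivalic anhydride | CC(C)(C)C(=O)OC(=O)CCCC(C)(C)O[Si](CC)(CC)CC
F2 | step 8 | (4S)-4-benzyl-3-[5-methyl-5-(triethylsilyloxy)hexanoyl]-1,3-oxazolidin-2-one | O=C(CCCC(C)(C)O[Si](CC)(CC)CC)N1[C@@H](Cc2ccccc2)COC1=O
F3 | step 8 | (4S)-4-benzyl-3-[(2R)-2-{[2,6-bis(tert-butyldimethylsilyloxy)-4-methoxyphenyl]methyl}-5-methyl-5-(triethylsilyloxy)hexanoyl]-1,3-oxazolidin-2-one | O=C([C@H](CCC(C)(C)O[Si](CC)(CC)CC)Cc1c(O[Si](C)(C)C(C)(C)C)cc(OC)cc1O[Si](C)(C)C(C)(C)C)N1[C@@H](Cc2ccccc2)COC1=O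
F4 | step 13 | 3-(tert-butyldimethylsilyloxy)-5-methoxy-2-[(2R)-5-methyl-2-(prop-1-en-2-yl)-5-(triethylsilyloxy)hexyl]phenol | C=C(C)[C@H](CCC(C)(C)O[Si](CC)(CC)CC)Cc1c(O)cc(OC)cc1O[Si](C)(C)C(C)(C)C
F5 | step 13 | 4-(tert-butyldimethylsilyloxy)-2-hydroxy-6-methoxy-3-[(2R)-5-methyl-2-(prop-1-en-2-yl)-5-(triethylsilyloxy)hexyl]benzaldehyde | C=C(C)[C@H](CCC(C)(C)O[Si](CC)(CC)CC)Cc1c(O)c(C=O)c(OC)cc1O[Si](C)(C)C(C)(C)C
F6 | step 13 | 1-{4-(tert-butyldimethylsilyloxy)-2-hydroxy-6-methoxy-3-[(2R)-5-methyl-2-(prop-1-en-2-yl)-5-(triethylsilyloxy)hexyl]phenyl}ethan-1-ol (both carbinol epimers) | C=C(C)[C@H](CCC(C)(C)O[Si](CC)(CC)CC)Cc1c(O)c(C(C)O)c(OC)cc1O[Si](C)(C)C(C)(C)C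
F7 | step 18 | 4-(tert-butyldimethylsilyloxy)-2-methoxybenzaldehyde | COc1cc(O[Si](C)(C)C(C)(C)C)ccc1C=O
F8 | step 18 | (2E)-1-{4-(tert-butyldimethylsilyloxy)-2-hydroxy-6-methoxy-3-[(2R)-5-methyl-2-(prop-1-en-2-yl)-5-(triethylsilyloxy)hexyl]phenyl}-3-[4-(tert-butyldimethylsilyloxy)-2-methoxyphenyl]prop-2-en-1-one | C=C(C)[C@H](CCC(C)(C)O[Si](CC)(CC)CC)Cc1c(O)c(C(=O)/C=C/c2ccc(O[Si](C)(C)C(C)(C)C)cc2OC)c(OC)cc1O[Si](C)(C)C(C)(C)C
F9 | step 18 | (2R)-7-(tert-butyldimethylsilyloxy)-2-[4-(tert-butyldimethylsilyloxy)-2-methoxyphenyl]-5-methoxy-8-[(2R)-5-methyl-2-(prop-1-en-2-yl)-5-(triethylsilyloxy)hexyl]-2,3-dihydro-4H-chromen-4-one | C=C(C)[C@H](CCC(C)(C)O[Si](CC)(CC)CC)Cc1c(O[Si](C)(C)C(C)(C)C)cc(OC)c2c1O[C@@H](c1ccc(O[Si](C)(C)C(C)(C)C)cc1OC)CC2=O
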